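**Retrosynthetic overview**
- The hindered ester C–O bond is cut last: Mitsunobu union (with inversion) of a salicylic acid fragment (ring A with its chain) and a resorcinol alcohol fragment (ring B with its chain), then global desilylation.
- Acid fragment: the ring A–chain bond comes from a carboxylate-directed C–H hydroarylation of a terminal alkene by 2-hydroxy-4-methoxybenzoic acid (the new step). That acid comes from resorcinol by Kolbe–Schmitt carboxylation and 4-O-methylation.
- Alcohol fragment: the ring B–chain bond comes from iridium-catalysed C–H borylation of resorcinol bis-silyl ether, bromodeboronation and B-alkyl Suzuki–Miyaura coupling.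
- Both carbinol centres come from (R)- and (S)-2-propyloxirane by copper-catalysed Grignard opening.
- No ring is built: both benzene rings are resorcinol; ring A and ring B are elaborated in parallel and joined at the ester.

Assumption: both enantiomers of 2-propyloxirane are bought enantiopure. The target is taken exactly as drawn: eight CH2 between ring A and its carbinol, seven in the ring B chain, both carbinol centres (R).

**Step 1**
Reactants: 1 resorcinol
Product: 2 2,4-dihydroxybenzoic acid
Conditions: KHCO3 (5 equiv), H2O, CO2 (1 atm), 100 °C then reflux; conc. HCl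
Reagents that add atoms: carbon dioxide, O=C=O; potassium hydrogencarbonate, [K+].OC([O-])=O (base and second CO2 source)
Why: Kolbe–Schmitt carboxylation of the resorcinolate, which under aqueous bicarbonate goes ortho to one OH and para to the other to give β-resorcylic acid.

**Step 2**
Reactants: 2 2,4-dihydroxybenzoic acid
Product: 3 2-hydroxy-4-methoxybenzoic acid
Conditions: Me2SO4 (1.1 equiv), aq. NaOH (2.2 equiv), 25 °C; then HCl
Reagents that add atoms: dimethyl sulfate, COS(=O)(=O)OC
Why: Williamson-type O-methylation of the dianion; only the carboxylate and the 4-OH are deprotonated, while the 2-OH stays locked in a hydrogen bond to the carboxylate, so the 4-phenoxide alone is methylated.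

**Step 3**
Reactants: 4 7-bromohept-1-ene; 5 (R)-2-propyloxirane
Product: 7 (4R)-dodec-11-en-4-ol, via hept-6-en-1-ylmagnesium bromide 6 (not isolated)
Conditions: 4, Mg, THF, reflux; then CuI (10 mol%), 5, THF, −30 → 0 °C; aq. HCl (1 M)
Reagents that add atoms: magnesium, [Mg] (held only in intermediate 6)
Why: Copper-catalysed Grignard opening of a terminal epoxide by SN2 attack at the unsubstituted CH2, so the C–O stereocentre of 5 is not touched and is carried over as (R).

**Step 4**
Reactants: 7 (4R)-dodec-11-en-4-ol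
Product: 8 tert-butyl{[(4R)-dodec-11-en-4-yl]oxy}dimethylsilane
Conditions: TBSCl, imidazole, DMF, rt
Reagents that add atoms: tert-butyldimethylsilyl chloride, CC(C)(C)[Si](C)(C)Cl
Why: Standard silyl ether protection of a secondary alcohol, which keeps it out of the ruthenium step and of the later Mitsunobu reaction; no bond at the stereocentre is broken.

**Step 5**
Reactants: 3 2-hydroxy-4-methoxybenzoic acid; 8 tert-butyl{[(4R)-dodec-11-en-4-yl]oxy}dimethylsilane
Product: 9 6-[(9R)-9-(tert-butyldimethylsilyloxy)dodecyl]-2-hydroxy-4-methoxybenzoic acid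
Conditions: [RuCl2(p-cymene)]2 (5 mol%), MesCO2K (30 mol%), 8 (1.5 equiv), PhMe, 110 °C, Ar, 24 h; aq. citric acid
Reagents that add atoms: none
Why: Proposed new method: carboxylate-directed, redox-neutral anti-Markovnikov hydroarylation of an unactivated terminal alkene by a salicylic-type benzoic acid on a divalent ruthenium biscarboxylate; the carboxylate of 3 binds ruthenium, the 2-OH···O=C hydrogen bond holds it in the ring plane, carboxylate-assisted concerted metalation–deprotonation cleaves the only ortho C–H bond (C6, meta to both oxygens and out of reach of electrophilic substitution) to give a five-membered ruthenacycle, 1,2-insertion of 8 with the aryl group going to the terminal carbon gives a seven-membered alkylruthenium species, and protonation by 3 or MesCO2H releases linear 9 without change of oxidation state; the closest known reaction types are the carboxylate-assisted ruthenium-catalysed linear hydroarylation of unactivated 1-alkenes by 2-arylpyridines and the carboxylate-directed ruthenium-catalysed ortho C–H functionalisation of benzoic acids with alkynes and acrylates; the remote (R) centre is untouched.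

**Step 6**
Reactants: 1 resorcinol
Product: 10 1,3-bis(triisopropylsilyloxy)benzene
Conditions: TIPSCl (2.3 equiv), imidazole, DMF, rt → 40 °C
Reagents that add atoms: triisopropylsilyl chloride, CC(C)[Si](Cl)(C(C)C)C(C)C
Why: Standard phenol silylation; the bulky, base-stable silyl groups shield C2, C4 and C6 for the borylation and survive the cross-coupling.

**Step 7**
Reactants: 10 1,3-bis(triisopropylsilyloxy)benzene
Product: 11 2-[3,5-bis(triisopropylsilyloxy)phenyl]-4,4,5,5-tetramethyl-1,3,2-dioxaborolane
Conditions: B2pin2 (0.7 equiv), [Ir(OMe)(cod)]2 (1.5 mol%), dtbpy (3 mol%), hexane, 80 °C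
Reagents that add atoms: bis(pinacolato)diboron, CC1(C)OB(OC1(C)C)B1OC(C)(C)C(C)(C)O1
Why: Iridium-catalysed, sterically controlled aromatic C–H borylation on a trivalent iridium tris(boryl) complex; C5 is the only C–H bond without an ortho substituent, so the boron goes meta to both oxygens.

**Step 8**
Reactants: 11 2-[3,5-bis(triisopropylsilyloxy)phenyl]-4,4,5,5-tetramethyl-1,3,2-dioxaborolane
Product: 12 1-bromo-3,5-bis(triisopropylsilyloxy)benzene
Conditions: CuBr2 (3 equiv), MeOH/THF/H2O, 80 °C
Reagents that add atoms: copper dibromide, [Cu+2].[Br-].[Br-]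
Why: Copper-mediated bromodeboronation; the aryl group moves from boron to divalent copper and the C–Br bond forms at the ipso carbon, so bromine lands at C5 and not at the electronically activated positions 2, 4 and 6.

**Step 9**
Reactants: 13 6-bromohex-1-ene; 14 (S)-2-propyloxirane
Product: 16 (4S)-undec-10-en-4-ol, via hex-5-en-1-ylmagnesium bromide 15 (not isolated)
Conditions: 13, Mg, THF, reflux; then CuI (10 mol%), 14, THF, −30 → 0 °C; aq. HCl (1 M)
Reagents that add atoms: magnesium, [Mg] (held only in intermediate 15)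
Why: Copper-catalysed Grignard opening of the terminal epoxide at CH2, which carries the (S) centre of 14 over unchanged; (S) is chosen because step 11 inverts it.

**Step 10**
Reactants: 16 (4S)-undec-10-en-4-ol; 12 1-bromo-3,5-bis(triisopropylsilyloxy)benzene
Product: 18 (4S)-11-[3,5-bis(triisopropylsilyloxy)phenyl]undecan-4-ol, via O,B-bis(9-borabicyclononyl) adduct 17 (not isolated)
Conditions: 16, 9-BBN (2.2 equiv), THF, 0 °C → rt; then 12, PdCl2(dppf) (5 mol%), aq. K3PO4 (3 M), DMF, 50 °C
Reagents that add atoms: 9-borabicyclo[3.3.1]nonane, B1C2CCCC1CCC2 (held only in intermediate 17)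
Why: Anti-Markovnikov hydroboration followed by B-alkyl Suzuki–Miyaura coupling on zerovalent palladium forms the ring B–CH2 bond; the first equivalent of borane masks the free OH as a borinate that the aqueous base hydrolyses, and the remote stereocentre is untouched.

**Step 11**
Reactants: 9 6-[(9R)-9-(tert-butyldimethylsilyloxy)dodecyl]-2-hydroxy-4-methoxybenzoic acid; 18 (4S)-11-[3,5-bis(triisopropylsilyloxy)phenyl]undecan-4-ol
Product: 19 (4R)-11-[3,5-bis(triisopropylsilyloxy)phenyl]undecan-4-yl 6-[(9R)-9-(tert-butyldimethylsilyloxy)dodecyl]-2-hydroxy-4-methoxybenzoate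
Conditions: 9 (1.2 equiv), PPh3, DIAD, PhMe, 0 °C → rt
Reagents that add atoms: none
Why: Mitsunobu esterification; the carboxylate attacks the alkoxyphosphonium ion of 18 by SN2, so the di-ortho-substituted acid need not be activated at its carbonyl, the carbinol centre is inverted from (S) to (R), and the hydrogen-bonded 2-OH does not react.

**Step 12**
Reactants: 19 (4R)-11-[3,5-bis(triisopropylsilyloxy)phenyl]undecan-4-yl 6-[(9R)-9-(tert-butyldimethylsilyloxy)dodecyl]-2-hydroxy-4-methoxybenzoate
Product: 20 5'-methoxy-integracin B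
Conditions: TBAF (5 equiv), THF, 0 °C → rt; AcOH quench
Reagents that add atoms: none
Why: Fluoride-mediated desilylation removes the two aryl silyl ethers and the alkyl silyl ether, while the hindered di-ortho-substituted benzoate and both stereocentres are inert to fluoride.

**Compound list**
1 | resorcinol (benzene-1,3-diol) | Oc1cccc(O)c1 | starting material
2 | 2,4-dihydroxybenzoic acid | OC(=O)c1ccc(O)cc1O | intermediate
3 | 2-hydroxy-4-methoxybenzoic acid | COc1ccc(C(=O)O)c(O)c1 | intermediate
4 | 7-bromohept-1-ene | C=CCCCCCBr | starting material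
5 | (R)-2-propyloxirane | CCC[C@@H]1CO1 | starting material
6 | hept-6-en-1-ylmagnesium bromide (formed in the flask) | C=CCCCCC[Mg]Br | intermediate
7 | (4R)-dodec-11-en-4-ol | CCC[C@@H](O)CCCCCCC=C | intermediate
8 | tert-butyl{[(4R)-dodec-11-en-4-yl]oxy}dimethylsilane | CCC[C@@H](O[Si](C)(C)C(C)(C)C)CCCCCCC=C | intermediate
9 | 6-[(9R)-9-(tert-butyldimethylsilyloxy)dodecyl]-2-hydroxy-4-methoxybenzoic acid | CCC[C@@H](O[Si](C)(C)C(C)(C)C)CCCCCCCCc1cc(OC)cc(O)c1C(=O)O | intermediate
10 | 1,3-bis(triisopropylsilyloxy)benzene | CC(C)[Si](Oc1cccc(O[Si](C(C)C)(C(C)C)C(C)C)c1)(C(C)C)C(C)C | intermediate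
11 | 2-[3,5-bis(triisopropylsilyloxy)phenyl]-4,4,5,5-tetramethyl-1,3,2-dioxaborolane | CC(C)[Si](Oc1cc(O[Si](C(C)C)(C(C)C)C(C)C)cc(B2OC(C)(C)C(C)(C)O2)c1)(C(C)C)C(C)C | intermediate
12 | 1-bromo-3,5-bis(triisopropylsilyloxy)benzene | CC(C)[Si](Oc1cc(Br)cc(O[Si](C(C)C)(C(C)C)C(C)C)c1)(C(C)C)C(C)C | intermediate
13 | 6-bromohex-1-ene | C=CCCCCBr | starting material
14 | (S)-2-propyloxirane | CCC[C@H]1CO1 | starting material
15 | hex-5-en-1-ylmagnesium bromide (formed in the flask) | C=CCCCC[Mg]Br | intermediate
16 | (4S)-undec-10-en-4-ol | CCC[C@H](O)CCCCCC=C | intermediate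
17 | 9-[(8S)-8-(9-borabicyclo[3.3.1]nonan-9-yloxy)undecyl]-9-borabicyclo[3.3.1]nonane (formed in the flask) | CCC[C@H](OB1C2CCCC1CCC2)CCCCCCCB1C2CCCC1CCC2 | intermediate
18 | (4S)-11-[3,5-bis(triisopropylsilyloxy)phenyl]undecan-4-ol | CCC[C@H](O)CCCCCCCc1cc(O[Si](C(C)C)(C(C)C)C(C)C)cc(O[Si](C(C)C)(C(C)C)C(C)C)c1 | intermediate
19 | (4R)-11-[3,5-bis(triisopropylsilyloxy)phenyl]undecan-4-yl 6-[(9R)-9-(tert-butyldimethylsilyloxy)dodecyl]-2-hydroxy-4-methoxybenzoate | CCC[C@@H](O[Si](C)(C)C(C)(C)C)CCCCCCCCc1cc(OC)cc(O)c1C(=O)O[C@H](CCC)CCCCCCCc1cc(O[Si](C(C)C)(C(C)C)C(C)C)cc(O[Si](C(C)C)(C(C)C)C(C)C)c1 | intermediate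
20 | 5'-methoxy-integracin B, (4R)-11-(3,5-dihydroxyphenyl)undecan-4-yl 2-hydroxy-6-[(9R)-9-hydroxydodecyl]-4-methoxybenzoate | CCC[C@@H](O)CCCCCCCCc1cc(OC)cc(O)c1C(=O)O[C@H](CCC)CCCCCCCc1cc(O)cc(O)c1 | target

**Totals**
Total step count: 12. Longest linear sequence: 6 (steps 6, 7, 8, 10, 11, 12).

**Steps most likely to fail**

Step 5 (the proposed hydroarylation). It can fail through binding of the catalyst by the salicylate, isomerisation of alkene 8 to internal alkenes, or protodecarboxylation of the electron-rich acid. The fallback makes the ring A–chain bond by cross-coupling and puts the carboxyl group in afterwards, all by known reactions. It sets out from alkene 8 and aryl bromide 12 and comes back to the route at acid 9. Hydroboration of 8 with 9-BBN (THF, rt) gives 9-[(9R)-9-(tert-butyldimethylsilyloxy)dodecyl]-9-borabicyclo[3.3.1]nonane F1. This is coupled in the same flask with 12 (PdCl2(dppf), aq. K3PO4, DMF, 50 °C; B-alkyl Suzuki–Miyaura coupling) to give tert-butyl({(4R)-12-[3,5-bis(triisopropylsilyloxy)phenyl]dodecan-4-yl}oxy)dimethylsilane F2. TBAF (2.1 equiv, THF, 0 °C, short time) removes only the two aryl silyl groups and gives 5-[(9R)-9-(tert-butyldimethylsilyloxy)dodecyl]benzene-1,3-diol F3. Carboxylation with methyl magnesium carbonate (MeOMgOCO2Me, DMF, 120 °C), the method used for olivetolic acid, places the carboxyl group between the chain and one hydroxyl and gives 6-[(9R)-9-(tert-butyldimethylsilyloxy)dodecyl]-2,4-dihydroxybenzoic acid F4. Methylation of its dianion as in step 2 (Me2SO4, NaOH, H2O/THF) gives 9.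

Step 8 (bromodeboronation). The hydrogen bromide formed in hot aqueous methanol may cleave the aryl silyl ethers, and the lipophilic boronate dissolves poorly. The fallback replaces the halide by a triflate made under neutral conditions. It sets out from boronate 11 and comes back to the route at alcohol 18. Oxidation of 11 with 2KHSO5·KHSO4·K2SO4 (acetone/H2O, rt) gives 3,5-bis(triisopropylsilyloxy)phenol F5. Tf2O and pyridine (CH2Cl2, 0 °C) give 3,5-bis(triisopropylsilyloxy)phenyl trifluoromethanesulfonate F6. This takes the place of 12 in the coupling with borane 17 under the conditions of step 10 and gives 18.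

Step 11 (Mitsunobu esterification). The hindered acid may react slowly, with elimination of the activated alcohol or partial retention. The fallback separates activation from displacement. It sets out from alcohol 18 and acid 9 and comes back to the route at ester 19. MsCl and Et3N (CH2Cl2, 0 °C) convert 18 with retention into (4S)-11-[3,5-bis(triisopropylsilyloxy)phenyl]undecan-4-yl methanesulfonate F7. Acid 9 with CsHCO3 (1 equiv) gives cesium 6-[(9R)-9-(tert-butyldimethylsilyloxy)dodecyl]-2-hydroxy-4-methoxybenzoate F8. This displaces the mesylate in DMF at 50 °C by SN2 with inversion and gives 19.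

**Further compounds**
F1 | step 5 | 9-[(9R)-9-(tert-butyldimethylsilyloxy)dodecyl]-9-borabicyclo[3.3.1]nonane | CCC[C@@H](O[Si](C)(C)C(C)(C)C)CCCCCCCCB1C2CCCC1CCC2
F2 | step 5 | tert-butyl({(4R)-12-[3,5-bis(triisopropylsilyloxy)phenyl]dodecan-4-yl}oxy)dimethylsilane | CCC[C@@H](O[Si](C)(C)C(C)(C)C)CCCCCCCCc1cc(O[Si](C(C)C)(C(C)C)C(C)C)cc(O[Si](C(C)C)(C(C)C)C(C)C)c1
F3 | step 5 | 5-[(9R)-9-(tert-butyldimethylsilyloxy)dodecyl]benzene-1,3-diol | CCC[C@@H](O[Si](C)(C)C(C)(C)C)CCCCCCCCc1cc(O)cc(O)c1
F4 | step 5 | 6-[(9R)-9-(tert-butyldimethylsilyloxy)dodecyl]-2,4-dihydroxybenzoic acid | CCC[C@@H](O[Si](C)(C)C(C)(C)C)CCCCCCCCc1cc(O)cc(O)c1C(=O)O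
F5 | step 8 | 3,5-bis(triisopropylsilyloxy)phenol | CC(C)[Si](Oc1cc(O)cc(O[Si](C(C)C)(C(C)C)C(C)C)c1)(C(C)C)C(C)C
F6 | step 8 | 3,5-bis(triisopropylsilyloxy)phenyl trifluoromethanesulfonate | CC(C)[Si](Oc1cc(OS(=O)(=O)C(F)(F)F)cc(O[Si](C(C)C)(C(C)C)C(C)C)c1)(C(C)C)C(C)C
F7 | step 11 | (4S)-11-[3,5-bis(triisopropylsilyloxy)phenyl]undecan-4-yl methanesulfonate | CCC[C@H](OS(C)(=O)=O)CCCCCCCc1cc(O[Si](C(C)C)(C(C)C)C(C)C)cc(O[Si](C(C)C)(C(C)C)C(C)C)c1
F8 | step 11 | cesium 6-[(9R)-9-(tert-butyldimethylsilyloxy)dodecyl]-2-hydroxy-4-methoxybenzoate | CCC[C@@H](O[Si](C)(C)C(C)(C)C)CCCCCCCCc1cc(OC)cc(O)c1C(=O)[O-].[Cs+]
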